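G 0.50 M; Q 12 mM; time 25 min

    G + Q ⇌ G.Q (K1 = 5.4 L mol⁻¹, k1 = 1.47 L mol⁻¹ s⁻¹)
    G.Q ⇌ L (K2 = 36.4, k2 = 0.741 s⁻¹)
    L → Q + J (k3 = 0.581 s⁻¹)
    2 G → G2 (k4 = 0.0238 L mol⁻¹ s⁻¹)
    G.Q + J → G.Q.J (k5 = 0.0590 L mol⁻¹ s⁻¹)
    Q + J → Q + X (k6 = 1.96 L mol⁻¹ s⁻¹)

- at 25 min, what has stopped the reaction, if anything has (no working catalyst is left / it is still moving / all of G has reacted / forward and back rates have come level)
- share of the G used up at 25 min
- X at 25 min, in percent of the G charged
- amount of J if the flask were left three thousand times as long, in percent of the G charged

- in percentages every species weighs as the G in it: one G2 or G.Q.J counts as two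
- where a step has two of a species, its rate is k times that concentration squared, and two are used at each turn
- the reaction counts as stopped when no species that holds the G changes by six tenths of a point or more over the second half of the time
- run time (flask): 25 min

The easy step comes first: at the charge, G goes to G2 at 11.9 mM s⁻¹, and that rate falls with [G] squared. The round through the catalyst takes more work. With G.Q and L at steady state, L stands to G.Q as 1.23, and the round runs at V[G]/(Km+[G]), with V = 3.85 mM s⁻¹ and Km = 0.301 M. Km is the half-rate concentration, the [G] at which the round gives half of V (the Michaelis constant). The charge lies above Km, and at steady state the round gives 2.40 mM s⁻¹ at the charge, slower than the loss to G2. Far below Km the round turns pseudo-first-order and, leaving the loss to G2 aside, [G] halves every 0.904 min, which is short against 25 min, so [G] should end far below its charge. J, with the catalyst counted as Q, halves in 0.491 min, also shorter than 25 min, so the J made should pass on to X, apart from what G.Q takes up.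

The round's share of the G used is B/(B+[G]([G]+Km)), where B is V divided by the doubled rate constant of the loss to G2, 0.0809 M^2. Holding [G]+Km at a constant h makes this integrable: a stretch of [G] yields (B/h) times the logarithm of the ratio of B+h[G] at its ends. With the steady state kept, the catalyst taken as intact and the J made counted as X, the smallest h on a stretch bounds X from above and the largest from below. On these terms, over the whole charge, the reckoning puts X between 36.0% and 56.5%. Cutting the stretch at [G] = Km tightens this to 39.7% and 50.5%.

The forecast says all of G has reacted, with 100% used, X at 44% (range 41% to 47%) and J at 0% on long standing, since J “is destroyed by free Q”. Its X lies above the lower bound and below the upper one, and its range is narrower than this bracket.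

At 25.0 min in the flask, all of G has reacted, with G at 0%, 100% used and X at 43.8%, above the lower bound and below the upper one; J stands at 0% on long standing. At 2.50 min in the flask, [G] stands at 0.0449 M, less than Km, and G2 already holds 55.1% of the G charged, against 55.8% at 25.0 min. The neighbour flask charged with 0.20 M of G starts below Km; a single stretch, on the same terms, puts its X between 65.1% and 74.8%, and it ends with X at 68.6%.

The constants used here were drawn at random within sensible limits; no experiment stands behind them.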